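**Plan**
- Retrosynthesis: one operation cuts both ester C–O bonds and the propargylic C(sp)–C(sp3) bond (alkyne carbon C-3 to CH2 C-2 of the butynyl chain). This leaves (5'-ethynyl-2,2'-bithiophen-5-yl)methanol, oxirane and 3-methylbutanoyl chloride. The thiophene–C(sp) bond is cut next, leading to 5'-bromo-2,2'-bithiophene-5-carbaldehyde, so the bithiophene is bought intact.
- Enabling feature: the ester oxygen on C-1 of the chain stands 1,2 to the propargylic carbon C-2, so O/C-1/C-2 are an opened oxirane ring. Its opening by the acetylide on ring A (the alkyne-bearing thiophene) creates a second primary lithium alkoxide beside the one on the CH2 at the α-carbon of ring B (the other thiophene). Both oxygens carry the same acyl group, so one acylation finishes both ends.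
- Forward order: alkyne installed on ring A; aldehyde on ring B reduced and the alkyne unmasked; then C2 extension and double acylation in one flask.
- Stereochemistry: the target has no stereocentre and no stereogenic double bond, so nothing needs control.

Key step: step 3

Assumption: 5'-bromo-2,2'-bithiophene-5-carbaldehyde (1) is taken as a catalogue compound, and oxirane is used as its commercial THF solution.

**Step 1**
Reactants: 1 5'-bromo-2,2'-bithiophene-5-carbaldehyde; 2 ethynyltrimethylsilane
Product: 3 5'-[(trimethylsilyl)ethynyl]-2,2'-bithiophene-5-carbaldehyde
Conditions: PdCl2(PPh3)2 (2 mol %), CuI (4 mol %), Et3N/THF, degassed, 50 °C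
Reagents that add atoms: none
Why: Sonogashira coupling; the α C–Br bond of ring A, activated through conjugation with the formyl group, should add oxidatively to zerovalent palladium and couple with the copper acetylide of 2, while the silyl cap prevents a second coupling and the aldehyde is inert.

**Step 2**
Reactants: 3 5'-[(trimethylsilyl)ethynyl]-2,2'-bithiophene-5-carbaldehyde
Product: 5 (5'-ethynyl-2,2'-bithiophen-5-yl)methanol, via silyl alcohol 4 (not isolated)
Conditions: NaBH4, MeOH/THF, 0 °C; then K2CO3 (cat.), rt
Reagents that add atoms: none
Why: Borohydride reduction of the aldehyde followed by methoxide-catalysed protodesilylation of the C(sp)–Si bond should give the alkynyl alcohol in one flask, since NaBH4 leaves the alkyne and both thiophene rings untouched.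

**Step 3**
Reactants: 5 (5'-ethynyl-2,2'-bithiophen-5-yl)methanol; 6 oxirane; 7 3-methylbutanoyl chloride
Product: 10 4-[5'-({(3-methylbutanoyl)oxy}methyl)-2,2'-bithiophen-5-yl]but-3-yn-1-yl 3-methylbutanoate (target), via dilithio acetylide alkoxide 8 (not isolated), via dilithium bis-alkoxide 9 (not isolated)
Conditions: n-BuLi (2.1 equiv), THF, –78 → 0 °C; DMPU, 6 (1.3 equiv, THF solution), 0 °C → rt, closed flask; argon purge; 7 (2.5 equiv), –20 °C → rt; aq. NaHCO3
Reagents that add atoms: none
Why: Double deprotonation should give the O,C-dilithio species 8, whose acetylide carbon opens oxirane by SN2 attack at a ring CH2, forming the C(sp)–C(sp3) bond and releasing the second primary alkoxide of 9; both lithium alkoxides are then O-acylated by 7 in the same flask, so one C–C and two C–O bonds are made without isolating the diol. The closest known reaction type is the β-hydroxyethylation of lithium arylacetylides with oxirane in THF with a dipolar cosolvent, joined to the acylation of lithium alkoxides by an acid chloride. No ring is closed and no stereocentre is formed. The selectivity needed is C- over O-alkylation of the dianion and no further oxirane insertion into the alkoxides; the acetylide is the more nucleophilic, last-formed site, lithium alkoxides are aggregated and poor nucleophiles toward oxirane, and the oxirane is limited to a small excess that is purged before acylation. Both α-positions of the bithiophene are substituted, so n-BuLi should metalate only O–H and C(sp)–H and no ring carbon.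

**Compound list**
1 | 5'-bromo-2,2'-bithiophene-5-carbaldehyde | O=Cc1ccc(-c2ccc(Br)s2)s1 | starting material
2 | ethynyltrimethylsilane | C#C[Si](C)(C)C | starting material
3 | 5'-[(trimethylsilyl)ethynyl]-2,2'-bithiophene-5-carbaldehyde | O=Cc1ccc(-c2ccc(C#C[Si](C)(C)C)s2)s1 | intermediate
4 | {5'-[(trimethylsilyl)ethynyl]-2,2'-bithiophen-5-yl}methanol | OCc1ccc(-c2ccc(C#C[Si](C)(C)C)s2)s1 | intermediate (not isolated)
5 | (5'-ethynyl-2,2'-bithiophen-5-yl)methanol | OCc1ccc(-c2ccc(C#C)s2)s1 | intermediate
6 | oxirane | C1CO1 | starting material
7 | 3-methylbutanoyl chloride | CC(C)CC(=O)Cl | starting material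
8 | lithium [5'-(lithioethynyl)-2,2'-bithiophen-5-yl]methoxide | [Li]OCc1ccc(-c2ccc(C#C[Li])s2)s1 | intermediate (not isolated)
9 | dilithium 4-[5'-(oxidomethyl)-2,2'-bithiophen-5-yl]but-3-yn-1-olate | [Li]OCCC#Cc1ccc(-c2ccc(CO[Li])s2)s1 | intermediate (not isolated)
10 | 4-[5'-({(3-methylbutanoyl)oxy}methyl)-2,2'-bithiophen-5-yl]but-3-yn-1-yl 3-methylbutanoate | CC(C)CC(=O)OCCC#Cc1ccc(-c2ccc(COC(=O)CC(C)C)s2)s1 | target

Total step count: 3. Longest linear sequence: 3 steps (from 1).

**Steps most likely to fail**

Step 3. Without a Lewis acid the delocalised arylacetylide may open oxirane slowly, further oxirane may insert into the lithium alkoxides, and unreacted acetylide would be C-acylated. The fallback sets out from 5 and brings in the C2 unit at the ester oxidation level, with a separate acylation. Coupling of 5 with ethyl diazoacetate under CuI catalysis (MeCN, rt) should form the same C(sp)–C(sp3) bond by carbene insertion at the copper acetylide and give ethyl 4-[5'-(hydroxymethyl)-2,2'-bithiophen-5-yl]but-3-ynoate F1. Reduction of the ester with i-Bu2AlH (CH2Cl2, –78 → 0 °C) should give the diol 4-[5'-(hydroxymethyl)-2,2'-bithiophen-5-yl]but-3-yn-1-ol F2. Acylation of both hydroxyl groups with 7 and pyridine (CH2Cl2, 0 °C) comes back to the route at 10.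

Step 2. The electron-rich free terminal alkyne may dimerise oxidatively or oligomerise during concentration and storage. The fallback sets out from 3 and never isolates the free alkyne. Reduction with NaBH4 alone gives silyl alcohol 4, which is isolated as a storable compound. Treatment of 4 with MeLi·LiBr (2.1 equiv, THF, 0 °C → rt) should deprotonate the O–H and cleave the C(sp)–Si bond by attack at silicon, generating the dilithio species directly. The fallback comes back to the route at 8, which is carried through the rest of step 3 unchanged.

Step 1. Copper-mediated oxidative homocoupling of the alkyne, or partial loss of the silyl cap in the amine medium followed by a second coupling, may erode the cross-coupling. The fallback sets out from 1 and uses a copper-free and amine-free Stille coupling with tributyl[(trimethylsilyl)ethynyl]stannane (Pd(PPh3)4, toluene, 90 °C). The alkynyl group is transferred from tin, and the fallback comes back to the route at 3.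

**Further compounds**
F1 | step 3 | ethyl 4-[5'-(hydroxymethyl)-2,2'-bithiophen-5-yl]but-3-ynoate | CCOC(=O)CC#Cc1ccc(-c2ccc(CO)s2)s1
F2 | step 3 | 4-[5'-(hydroxymethyl)-2,2'-bithiophen-5-yl]but-3-yn-1-ol | OCCC#Cc1ccc(-c2ccc(CO)s2)s1
F0 | step 2 | none | none
F0 | step 1 | none | none
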